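**Retrosynthetic overview**
- Commercial andrographolide 1 already holds rings A and B, the lactone carbons and all five ring stereocentres of the target, so no ring is built and no stereocentre has to be set.
- First disconnection (first forward step): the C11=C12/C13=C14 diene of diol 2 comes from 1 by 1,4-loss of water (C14–OH and H-11).
- Second disconnection (last forward step, key bond): the O19–acyl C–O bond, made from 2 and isopropenyl acetate 3 by a borinic-acid-catalysed site-selective acetyl transfer through borinate 4, giving target 5.
- Order: dehydration first (removes the third hydroxyl), site-selective C–O bond formation last under near-neutral conditions.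

Assumption: andrographolide, the bulk extract product of Andrographis paniculata sold in kilogram lots, counts as a cheap commercial starting material; its natural configuration matches the target SMILES centre by centre (the target is 19-O-acetyl-14-deoxy-11,12-didehydroandrographolide).

Step 1
Reactants: 1 andrographolide
Product: 2 14-deoxy-11,12-didehydroandrographolide
Conditions: neutral Al2O3, pyridine, reflux, 6 h; filter, evaporate, crystallise
Reagents that add atoms: none
Why: Vinylogous E1cB 1,4-dehydration on the alumina surface: pyridine removes the γ-proton H-11, the extended dienolate expels the C14 hydroxyl, and the conjugated diene-butenolide forms with the thermodynamic E geometry at C11=C12; the five ring stereocentres and the exocyclic alkene are untouched, and the alumina is filtered off unchanged.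

Step 2
Reactants: 2 14-deoxy-11,12-didehydroandrographolide; 3 isopropenyl acetate
Product: 5 19-O-acetyl-14-deoxy-11,12-didehydroandrographolide, via cyclic diphenylborinate ate complex 4 (not isolated)
Conditions: (Ph2B)2O (5 mol %), i-Pr2NEt (20 mol %), isopropenyl acetate (1.5 equiv), MeCN, 40 °C, 12–24 h
Reagents that add atoms: isopropenyl acetate, CC(=C)OC(C)=O
Why: Proposed new method: borinic-acid-catalysed, salt-free site-selective transacetylation of a 1,3-diol with an enol ester. Diphenylborinic acid (from the anhydride) and the amine reversibly convert the 3,19-diol into the six-membered tetracoordinate borinate 4, helped by the quaternary C4 between the two carbinol carbons, and its oxygens are far more nucleophilic than free hydroxyls. The primary O19 attacks the enol ester by nucleophilic acyl substitution, because O3 is shielded by C2-H2, the C4 methyl and the boron-bound phenyls. The expelled acetone enolate is protonated by i-Pr2NEtH+, so boron and base both turn over and acetone is the only by-product. The enol ester does not acylate free alcohols under these conditions, so there is no background path to the 3-acetate or the diacetate, and monoacetate 5 can no longer chelate boron. No stereocentre is formed or touched. Closest known reaction type: diarylborinic-acid-catalysed regioselective O-acylation of diols with acyl chlorides and stoichiometric amine, together with base-catalysed transesterification of enol esters.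

**Compound list**
1 | andrographolide; (3E,4S)-3-{2-[(1R,4aS,5R,6R,8aS)-6-hydroxy-5-(hydroxymethyl)-5,8a-dimethyl-2-methylidenedecahydronaphthalen-1-yl]ethylidene}-4-hydroxyoxolan-2-one | C=C1CC[C@@H]2[C@](C)(CO)[C@H](O)CC[C@@]2(C)[C@@H]1C/C=C1/C(=O)OC[C@H]1O | starting material
2 | 14-deoxy-11,12-didehydroandrographolide; 3-{(E)-2-[(1R,4aS,5R,6R,8aR)-6-hydroxy-5-(hydroxymethyl)-5,8a-dimethyl-2-methylidenedecahydronaphthalen-1-yl]ethenyl}furan-2(5H)-one (same spatial arrangement as 1; 3-OH and 19-CH2OH free) | C=C1CC[C@@H]2[C@](C)(CO)[C@H](O)CC[C@@]2(C)[C@@H]1/C=C/C1=CCOC1=O | intermediate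
3 | isopropenyl acetate (prop-1-en-2-yl acetate) | CC(=C)OC(C)=O | starting material
4 | N-ethyl-N,N-diisopropylammonium salt of the tetracoordinate borate in which O3 and O19 of 2 are bridged by a BPh2 unit (2,2-diphenyl-1,3,2-dioxaborinane ate complex fused to ring A; not isolated) | C=C1CC[C@@H]2[C@]3(C)CO[B-](c4ccccc4)(c4ccccc4)O[C@@H]3CC[C@@]2(C)[C@@H]1/C=C/C1=CCOC1=O.CC[NH+](C(C)C)C(C)C | intermediate
5 | 19-O-acetyl-14-deoxy-11,12-didehydroandrographolide; [(1R,2R,4aR,5R,8aS)-2-hydroxy-1,4a-dimethyl-6-methylidene-5-[(E)-2-(2-oxo-2,5-dihydrofuran-3-yl)ethenyl]decahydronaphthalen-1-yl]methyl acetate (compound 2 with the primary C19 hydroxyl acetylated, C3 hydroxyl free) | C=C1CC[C@@H]2[C@](C)(COC(C)=O)[C@H](O)CC[C@@]2(C)[C@@H]1/C=C/C1=CCOC1=O | target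

**Total step count:** 2
**Longest linear sequence:** 2

**Steps most likely to fail** (the route has only two steps, so both are ranked; there is no third)

Step 2, the proposed new step, is the most likely to fail. The borinate 4 may be too weak a nucleophile for the enol ester, giving low conversion. The fallback is known chemistry and replaces boron catalysis by stoichiometric tin activation. It sets out from 2: Bu2SnO (1.05 equiv) in toluene at reflux with azeotropic removal of water gives the 3,19-O-dibutylstannylene acetal of 2 F1. Acetyl chloride (1.05 equiv) in CH2Cl2 at 0 °C then acylates the primary oxygen, the usual regiochemistry of stannylene acetals, to give 19-O-acetyl-3-O-(chlorodibutylstannyl)-14-deoxy-11,12-didehydroandrographolide F2. Aqueous NaHCO3 work-up hydrolyses the tin ether, and the fallback comes back to the route at 5.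

Step 1 is second. Alumina of variable activity may give incomplete dehydration or by-products such as migration of the exocyclic alkene. The fallback is known chemistry and replaces direct dehydration by protection, activation and elimination. It sets out from 1: 2,2-dimethoxypropane and catalytic pyridinium p-toluenesulfonate in CH2Cl2/acetone give 3,19-O-isopropylideneandrographolide F3. Ac2O, Et3N and catalytic 4-(dimethylamino)pyridine in CH2Cl2 at 0 °C give 14-O-acetyl-3,19-O-isopropylideneandrographolide F4. 1,8-Diazabicyclo[5.4.0]undec-7-ene in toluene at 60 °C eliminates acetic acid (E1cB) to give 3,19-O-isopropylidene-14-deoxy-11,12-didehydroandrographolide F5. Aqueous acetic acid (7:3) at room temperature removes the acetonide, and the fallback comes back to the route at 2.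

**Further compounds**
F1 | step 2 | 3,19-O-dibutylstannylene acetal of 14-deoxy-11,12-didehydroandrographolide | C=C1CC[C@@H]2[C@]3(C)CO[Sn](CCCC)(CCCC)O[C@@H]3CC[C@@]2(C)[C@@H]1/C=C/C1=CCOC1=O
F2 | step 2 | 19-O-acetyl-3-O-(chlorodibutylstannyl)-14-deoxy-11,12-didehydroandrographolide | C=C1CC[C@@H]2[C@](C)(COC(C)=O)[C@H](O[Sn](Cl)(CCCC)CCCC)CC[C@@]2(C)[C@@H]1/C=C/C1=CCOC1=O
F3 | step 1 | 3,19-O-isopropylideneandrographolide | C=C1CC[C@@H]2[C@]3(C)COC(C)(C)O[C@@H]3CC[C@@]2(C)[C@@H]1C/C=C1/C(=O)OC[C@H]1O
F4 | step 1 | 14-O-acetyl-3,19-O-isopropylideneandrographolide | C=C1CC[C@@H]2[C@]3(C)COC(C)(C)O[C@@H]3CC[C@@]2(C)[C@@H]1C/C=C1/C(=O)OC[C@H]1OC(C)=O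
F5 | step 1 | 3,19-O-isopropylidene-14-deoxy-11,12-didehydroandrographolide | C=C1CC[C@@H]2[C@]3(C)COC(C)(C)O[C@@H]3CC[C@@]2(C)[C@@H]1/C=C/C1=CCOC1=O
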